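**Retrosynthetic overview**

1. Target 22 ← diol 21 (bis-acetylation) ← C2 ketone 20 (dissolving-metal reduction gives the equatorial 2-OH and removes the benzyl group). The C2 carbonyl and the C4 gem-dimethyl group of 20 come from the C4 ketone 15 by enone formation, MeLi addition, oxidative 1,3-transposition and cuprate addition.
2. Key disconnection: ring B of 15 is opened at C5–C6 and at C8–C9. This releases C6–C7=C8(–C17) as (Z)-1-bromo-3-iodobut-2-ene 12 and leaves the ring A silyl enol ether 9. Forward, in one flask: the C5 enolate is alkylated by the allylic bromide, then the C8 vinyl radical closes ring B 6-exo-trig onto the C9=C11 alkene.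
3. Feature that makes this possible: ring B is a cyclohexene whose C7=C8 double bond (carrying the C17 methyl) lies between the allylic CH2 C6 and the allylic CH C9. The three ring carbons C6–C7–C8 are therefore a 2-butenyl unit tied to ring A only through C5 (α to a C4 carbonyl) and through C9 (one end of an alkene on the quaternary C10).
4. 9 ← copper-catalysed asymmetric conjugate addition of the (E)-alkenylalane from alkyne 5 to 3-methylcyclohex-2-en-1-one 6 (sets C10 and marks C5 as the enolate carbon); 5 ← methyl hydrogen (R)-3-methylglutarate 1 (brings C13).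
5. Order of ring formation: ring A is bought with 6; ring B is closed in the key step, which also sets C5 and C9.

Key step: step 8

Remark: labdane numbering is used only as a numbering frame (C20 = methyl on C10, C17 = methyl on C8, C18/C19 = methyls on C4, C11–C16 = side chain); in every bicyclic compound H5 and H9 are anti to C20, the C9 side chain is cis to C20, C13 is S (R in F1), and the absolute configuration is the one written in the SMILES.

**Route**

Step 1
Reactants: 1 methyl hydrogen (R)-3-methylglutarate
Product: 2 methyl (3R)-5-hydroxy-3-methylpentanoate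
Conditions: BH3·SMe2, THF, 0 °C → rt; then H2O
Reagents that add atoms: none
Why: Borane reduces the free carboxylic acid much faster than the methyl ester (chemoselective acid reduction), so the two arms of the glutarate are differentiated and the C13 stereocentre is untouched.

Step 2
Reactants: 2 methyl (3R)-5-hydroxy-3-methylpentanoate
Product: 3 methyl (3R)-5-(benzyloxy)-3-methylpentanoate
Conditions: BnOC(=NH)CCl3, TfOH (cat.), CH2Cl2/cyclohexane, 0 °C → rt
Reagents that add atoms: benzyl 2,2,2-trichloroacetimidate, ClC(Cl)(Cl)C(=N)OCc1ccccc1
Why: Acid-catalysed O-benzylation with the trichloroacetimidate avoids the basic conditions under which the δ-hydroxy ester would lactonise.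

Step 3
Reactants: 3 methyl (3R)-5-(benzyloxy)-3-methylpentanoate
Product: 4 (3R)-5-(benzyloxy)-3-methylpentanal
Conditions: i-Bu2AlH (1.05 equiv), CH2Cl2, −78 °C; then aq. KNaC4H4O6
Reagents that add atoms: none
Why: Partial ester reduction stops at the aluminium hemiacetal at −78 °C and gives the aldehyde on work-up; the stereocentre is β to the carbonyl and cannot epimerise.

Step 4
Reactants: 4 (3R)-5-(benzyloxy)-3-methylpentanal
Product: 5 benzyl (3S)-3-methylhex-5-yn-1-yl ether
Conditions: dimethyl (1-diazo-2-oxopropyl)phosphonate, K2CO3, MeOH, 0 °C → rt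
Reagents that add atoms: dimethyl (1-diazo-2-oxopropyl)phosphonate, COP(=O)(OC)C(=[N+]=[N-])C(C)=O
Why: The Ohira–Bestmann (Seyferth–Gilbert) homologation converts the aldehyde into the terminal alkyne under mild base and adds the carbon that becomes C9.

Step 5
Reactants: 5 benzyl (3S)-3-methylhex-5-yn-1-yl ether, 6 3-methylcyclohex-2-en-1-one
Product: 9 trimethyl({(3S)-3-[(1E,4S)-6-(benzyloxy)-4-methylhex-1-en-1-yl]-3-methylcyclohex-1-en-1-yl}oxy)silane, via alkenylalane 7 (not isolated), via aluminium enolate 8 (not isolated)
Conditions: i-Bu2AlH, heptane, 50 °C; then 6, Cu(O2CC4H3S) (10 mol %), Ph2P–N[CH(CH3)(2-naphthyl)]2 (11 mol %, single enantiomer), Et2O, −30 °C; then Me3SiOTf, −30 → 0 °C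
Reagents that add atoms: trimethylsilyl trifluoromethanesulfonate, C[Si](C)(C)OS(=O)(=O)C(F)(F)F
Why: syn-Hydroalumination of the terminal alkyne gives the (E)-alkenylalane 7, whose alkenyl group is transferred in a copper-catalysed asymmetric conjugate addition to the β-methyl enone (face selection by the chiral phosphinamine–copper complex sets the quaternary C10 centre, the ligand antipode that gives the (S) centre being used), and O-silylation of the aluminium enolate 8 fixes the enol double bond at C4=C5 for the next step.

Step 6
Reactants: 10 but-2-yn-1-ol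
Product: 11 (Z)-3-iodobut-2-en-1-ol
Conditions: NaAlH2(OCH2CH2OCH3)2, Et2O, 0 °C → rt; then I2, −78 °C → rt
Reagents that add atoms: iodine, II
Why: Alkoxide-directed trans-hydroalumination of the propargylic alcohol places aluminium on C3 and hydrogen on C2, and iodinolysis of the vinyl–aluminium bond with retention gives the (Z)-vinyl iodide.

Step 7
Reactants: 11 (Z)-3-iodobut-2-en-1-ol
Product: 12 (Z)-1-bromo-3-iodobut-2-ene
Conditions: CBr4, PPh3, CH2Cl2, 0 °C
Reagents that add atoms: carbon tetrabromide, BrC(Br)(Br)Br
Why: The Appel reaction converts the primary allylic alcohol into the bromide under neutral conditions that leave the vinyl iodide and the alkene geometry intact.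

Step 8
Reactants: 9 trimethyl({(3S)-3-[(1E,4S)-6-(benzyloxy)-4-methylhex-1-en-1-yl]-3-methylcyclohex-1-en-1-yl}oxy)silane, 12 (Z)-1-bromo-3-iodobut-2-ene
Product: 15 15-(benzyloxy)-18,19-dinorlabd-7-en-4-one (trans-fused), via lithium enolate 13 (not isolated), via iodo ketone 14 (not isolated)
Conditions: MeLi, THF, 0 °C; then 12, DMPU, −78 → −20 °C; then Bu3SnH (slow addition), Et3B, air, toluene, 0 °C → rt; one flask, 14 not isolated
Reagents that add atoms: none
Why: Methyllithium cleaves the silyl enol ether to the regiodefined lithium enolate 13, which is C-alkylated at C5 by the allylic bromide of 12 (SN2, the vinyl iodide being inert to enolates) to give 14; tributyltin radicals then abstract iodine from 14, the C8 vinyl radical adds to C9 of the pendant (E)-alkene and the resulting C11 radical is reduced by the stannane. The closest known reaction types are the regiospecific alkylation of lithium enolates released from silyl enol ethers and the tin hydride mediated cyclisation of vinyl radicals onto a tethered alkene. Ring B is the only ring closed, in a 6-exo-trig mode in which the double bond of the vinyl radical ends up endocyclic as the C7=C8 alkene carrying the C17 methyl. C5 is controlled by the adjacent quaternary C10: the electrophile enters the enolate axially and anti to the pseudoaxial alkenyl group, that is cis to the C20 methyl, which places C6 and C9 trans-diequatorial on ring A and so leads to the trans ring fusion. C9 is controlled by the chair-like transition state of the ring closure, in which the alkene carbon C11 is pseudo-equatorial, so that H9 ends up anti to C20 and the side chain cis to it. The step needs site selectivity in the alkylation (secured by the enol double bond fixed at C4=C5 in step 5 and by the much higher reactivity of the allylic bromide over the vinyl iodide) and ring closure faster than reduction of the vinyl radical (secured by slow addition of the stannane and the fast 6-exo closure of the sp2 radical).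

Step 9
Reactants: 15 15-(benzyloxy)-18,19-dinorlabd-7-en-4-one
Product: 17 15-(benzyloxy)-18,19-dinorlabda-2,7-dien-4-one, via lithium enolate 16 (not isolated)
Conditions: LiN(i-Pr)2, THF, −78 °C; then PhS(Cl)=N-t-Bu, −78 °C
Reagents that add atoms: none
Why: Kinetic deprotonation takes place at the unhindered C3 methylene and not at the ring-fusion C5–H, and the enolate 16 is dehydrogenated by attack on sulfur of the sulfinimidoyl chloride followed by syn-elimination of the sulfenamide (a one-flask alternative to the Saegusa–Ito oxidation), giving the C2=C3 enone.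

Step 10
Reactants: 17 15-(benzyloxy)-18,19-dinorlabda-2,7-dien-4-one
Product: 18 15-(benzyloxy)-19-norlabda-2,7-dien-4-ol (configuration at C4 not defined)
Conditions: MeLi, Et2O, −78 °C; then H2O
Reagents that add atoms: methyllithium, [Li]C
Why: The hard methyllithium adds 1,2 to the enone carbonyl to give the tertiary allylic alcohol; the configuration of the new carbinol centre is irrelevant because the centre becomes sp2 in the next step.

Step 11
Reactants: 18 15-(benzyloxy)-19-norlabda-2,7-dien-4-ol
Product: 19 15-(benzyloxy)-19-norlabda-3,7-dien-2-one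
Conditions: [C5H5NH][CrO3Cl] (pyridinium chlorochromate), 4 Å molecular sieves, CH2Cl2, rt
Reagents that add atoms: pyridinium chlorochromate, [O-][Cr](=O)(=O)Cl.c1cc[nH+]cc1
Why: Dauben–Babler oxidative transposition: the chromate ester of the tertiary allylic alcohol undergoes a [3,3]-shift to C2 and is oxidised there, which moves the oxygen to C2 and the double bond to C3=C4.

Step 12
Reactants: 19 15-(benzyloxy)-19-norlabda-3,7-dien-2-one
Product: 20 15-(benzyloxy)labd-7-en-2-one
Conditions: Me2CuLi (from MeLi and CuI), Et2O, −20 → 0 °C; then H2O
Reagents that add atoms: lithium dimethylcuprate, [Li+].C[Cu-]C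
Why: Conjugate addition of the Gilman cuprate to the β-methyl enone (the same reaction type as the methylation of isophorone) installs the second methyl group on C4 without creating a stereocentre.

Step 13
Reactants: 20 15-(benzyloxy)labd-7-en-2-one
Product: 21 labd-7-ene-2,15-diol (2-OH equatorial, trans to C20)
Conditions: Li, NH3 (l), THF, −78 → −33 °C; then NH4Cl
Reagents that add atoms: none
Why: Dissolving-metal reduction of the ketone gives the thermodynamically favoured equatorial alcohol at C2 (an axial hydroxyl would be syn-axial to C20 and to the axial C4 methyl), the benzyl ether is cleaved by the same reagent and the isolated trisubstituted alkene is not reduced.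

Step 14
Reactants: 21 labd-7-ene-2,15-diol
Product: 22 labd-7-ene-2,15-diyl diacetate (target)
Conditions: Ac2O, pyridine, DMAP (cat.), CH2Cl2, rt
Reagents that add atoms: acetic anhydride, CC(=O)OC(C)=O
Why: DMAP-catalysed acylation esterifies the primary C15 and the secondary equatorial C2 hydroxyl groups.

**Compound list**

1 | methyl hydrogen (R)-3-methylglutarate [(3R)-5-methoxy-3-methyl-5-oxopentanoic acid] | COC(=O)C[C@H](C)CC(=O)O | starting material
2 | methyl (3R)-5-hydroxy-3-methylpentanoate | COC(=O)C[C@H](C)CCO | intermediate
3 | methyl (3R)-5-(benzyloxy)-3-methylpentanoate | COC(=O)C[C@H](C)CCOCc1ccccc1 | intermediate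
4 | (3R)-5-(benzyloxy)-3-methylpentanal | O=CC[C@H](C)CCOCc1ccccc1 | intermediate
5 | benzyl (3S)-3-methylhex-5-yn-1-yl ether | C#CC[C@H](C)CCOCc1ccccc1 | intermediate
6 | 3-methylcyclohex-2-en-1-one | CC1=CC(=O)CCC1 | starting material
7 | diisobutyl[(1E,4S)-6-(benzyloxy)-4-methylhex-1-en-1-yl]aluminium (not isolated) | CC(C)C[Al](CC(C)C)/C=C/C[C@H](C)CCOCc1ccccc1 | intermediate
8 | diisobutylaluminium (3S)-3-[(1E,4S)-6-(benzyloxy)-4-methylhex-1-en-1-yl]-3-methylcyclohex-1-en-1-olate (not isolated) | CC(C)C[Al](CC(C)C)OC1=C[C@](C)(/C=C/C[C@H](C)CCOCc2ccccc2)CCC1 | intermediate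
9 | trimethyl({(3S)-3-[(1E,4S)-6-(benzyloxy)-4-methylhex-1-en-1-yl]-3-methylcyclohex-1-en-1-yl}oxy)silane | C[Si](C)(C)OC1=C[C@](C)(/C=C/C[C@H](C)CCOCc2ccccc2)CCC1 | intermediate
10 | but-2-yn-1-ol | CC#CCO | starting material
11 | (Z)-3-iodobut-2-en-1-ol | OC/C=C(\I)C | intermediate
12 | (Z)-1-bromo-3-iodobut-2-ene | BrC/C=C(\I)C | intermediate
13 | lithium (3S)-3-[(1E,4S)-6-(benzyloxy)-4-methylhex-1-en-1-yl]-3-methylcyclohex-1-en-1-olate (not isolated) | [Li]OC1=C[C@](C)(/C=C/C[C@H](C)CCOCc2ccccc2)CCC1 | intermediate
14 | (2S,3S)-3-[(1E,4S)-6-(benzyloxy)-4-methylhex-1-en-1-yl]-2-[(2Z)-3-iodobut-2-en-1-yl]-3-methylcyclohexan-1-one; iodobutenyl group cis to the ring methyl (not isolated) | O=C1CCC[C@@](C)(/C=C/C[C@H](C)CCOCc2ccccc2)[C@@H]1C/C=C(\I)C | intermediate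
15 | 15-(benzyloxy)-18,19-dinorlabd-7-en-4-one; trans-fused, H5 and H9 anti to C20 | c1ccccc1COCC[C@@H](C)CC[C@@H]1C(C)=CC[C@@H]2C(=O)CCC[C@@]12C | intermediate
16 | lithium 15-(benzyloxy)-18,19-dinorlabda-3,7-dien-4-olate (not isolated) | c1ccccc1COCC[C@@H](C)CC[C@@H]1C(C)=CC[C@@H]2C(O[Li])=CCC[C@@]12C | intermediate
17 | 15-(benzyloxy)-18,19-dinorlabda-2,7-dien-4-one | c1ccccc1COCC[C@@H](C)CC[C@@H]1C(C)=CC[C@@H]2C(=O)C=CC[C@@]12C | intermediate
18 | 15-(benzyloxy)-19-norlabda-2,7-dien-4-ol; C4 configuration not defined | c1ccccc1COCC[C@@H](C)CC[C@@H]1C(C)=CC[C@@H]2C(C)(O)C=CC[C@@]12C | intermediate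
19 | 15-(benzyloxy)-19-norlabda-3,7-dien-2-one | c1ccccc1COCC[C@@H](C)CC[C@@H]1C(C)=CC[C@@H]2C(C)=CC(=O)C[C@@]12C | intermediate
20 | 15-(benzyloxy)labd-7-en-2-one | c1ccccc1COCC[C@@H](C)CC[C@@H]1C(C)=CC[C@@H]2C(C)(C)CC(=O)C[C@@]12C | intermediate
21 | labd-7-ene-2,15-diol; 2-OH equatorial and trans to C20 | OCC[C@@H](C)CC[C@@H]1C(C)=CC[C@@H]2C(C)(C)C[C@@H](O)C[C@@]12C | intermediate
22 | labd-7-ene-2,15-diyl diacetate; 2-OAc equatorial and trans to C20, 13S | CC(=O)OCC[C@@H](C)CC[C@@H]1C(C)=CC[C@@H]2C(C)(C)C[C@@H](OC(C)=O)C[C@@]12C | target

**Step count and risks**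

Total step count: 14. Longest linear sequence: 12 steps (steps 1–5, then 8–14); steps 6 and 7 make the C4 building block 12.

The three steps most likely to fail:

Step 8. Three processes threaten it. The C8 vinyl radical may be reduced by the stannane before it reaches C9. The ring may close through the boat-like transition state, which would invert C9. The enolate may be alkylated on the face cis to the alkenyl group, or equilibrate to the C3 side, which would give the cis-fused series. The fallback makes the two bonds in separate operations and closes the ring with palladium instead of a radical. It sets out from iodo ketone 14, now isolated after aqueous work-up of the alkylation of 9, so that C5 epimers can be separated. An intramolecular Heck reaction (Pd(OAc)2, PPh3, Ag2CO3, MeCN, 80 °C) follows: the (Z)-iodide places palladium cis to C6, insertion is 6-exo-trig and β-hydride elimination towards C12 is intended. This would give 15-(benzyloxy)-18,19-dinorlabda-7,11-dien-4-one F1. Diimide (2-nitrobenzenesulfonohydrazide, Et3N, CH2Cl2, rt) then saturates only the disubstituted C11=C12 bond, and the route is rejoined at 15.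

Step 12. The methyl group has to enter C4 syn-axial to the C20 methyl, so conjugate addition may be outrun by 1,2-addition or by γ-deprotonation of the enone. The fallback sets out from 19 and brings in the last carbon as a methylene. Corey–Chaykovsky methylenation (Me3S(O)I, NaH, DMSO, rt) would give the cyclopropyl ketone 15-(benzyloxy)-3,19-cyclolabd-7-en-2-one F2. Li in NH3/THF (−78 → −33 °C) then cleaves the C3–C19 cyclopropane bond, the one that overlaps with the carbonyl π system, and so turns C19 into the second C4 methyl. Addition of EtOH and further Li in the same flask reduces the ketone to the equatorial alcohol and removes the benzyl group. The route is rejoined at diol 21.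

Step 5. Facial discrimination in the copper-catalysed alkenyl transfer may be incomplete, and the minor C10 epimer could not be removed because C13 is remote. An isobutyl group may be transferred in place of the alkenyl group, or O-silylation of the aluminium enolate may be incomplete. The fallback exchanges the roles of the two C10 substituents and sets out from alkyne 5. Hydrozirconation (Cp2Zr(H)Cl, THF) and iodinolysis would give benzyl (3S,5E)-6-iodo-3-methylhex-5-en-1-yl ether F3. Iodine–lithium exchange (t-BuLi, Et2O, −78 °C), addition to 3-ethoxycyclohex-2-en-1-one and acid work-up (Stork–Danheiser sequence) would give 3-[(1E,4S)-6-(benzyloxy)-4-methylhex-1-en-1-yl]cyclohex-2-en-1-one F4. Copper-catalysed asymmetric 1,4-addition of MeMgBr (Cu(OTf)2, chiral N-heterocyclic carbene ligand, Et2O, −30 °C) with Me3SiCl/Et3N trapping then rejoins the route at 9.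

**Further compounds**

F1 | step 8 | 15-(benzyloxy)-18,19-dinorlabda-7,11-dien-4-one (11E) | c1ccccc1COCC[C@@H](C)/C=C/[C@@H]1C(C)=CC[C@@H]2C(=O)CCC[C@@]12C
F2 | step 12 | 15-(benzyloxy)-3,19-cyclolabd-7-en-2-one (cyclopropane C3–C4–C19; configuration at C3 and C4 not defined) | c1ccccc1COCC[C@@H](C)CC[C@@H]1C(C)=CC[C@@H]2C3(C)CC3C(=O)C[C@@]12C
F3 | step 5 | benzyl (3S,5E)-6-iodo-3-methylhex-5-en-1-yl ether | I/C=C/C[C@H](C)CCOCc1ccccc1
F4 | step 5 | 3-[(1E,4S)-6-(benzyloxy)-4-methylhex-1-en-1-yl]cyclohex-2-en-1-one | O=C1C=C(/C=C/C[C@H](C)CCOCc2ccccc2)CCC1
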